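The target is numbered as a heptane: C1 is the ring CHBr carbon, C2 the ring CH carbon, C3 the exocyclic CBr2 carbon. Everything rests on disconnecting C2–C3. The key step exploits that the oxirane oxygen sits on C2 between two bromine-bearing carbons (C1 in the ring, C3 outside it): the ring is a closed β-bromo alkoxide, so C2 is a masked aldehyde carbon and C3 a carbenoid carbon. Enantioselective 1,2-addition of (1,1-dibromopentyl)lithium, held in a chiral lithium amide aggregate, to dibromoacetaldehyde forms this bond, sets C2 and assembles all four bromines of (S)-1,1,3,3-tetrabromoheptan-2-ol in one operation from 1,1-dibromopentane; base then closes the trans-bromooxirane.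

Key step: step 2

Assumption: dibromoacetaldehyde (3) is taken as a purchasable compound and is distilled to the anhydrous monomer before use.
Assumption: both enantiomers of 2-(pyrrolidin-1-ylmethyl)pyrrolidine are commercial; the route is written for the one whose amide gives (S)-6.

Step 1
Reactants: 1 pentanal
Product: 2 1,1-dibromopentane
Conditions: (PhO)3P, Br2, Et3N, CH2Cl2, −60 °C to rt
Reagents that add atoms: bromine, BrBr
Why: Dibromotriphenoxyphosphorane formed in the flask activates the carbonyl oxygen as a phosphorus-bound leaving group and bromide substitutes twice (deoxygenative gem-dibromination of an aldehyde with a phosphite–halogen reagent, Appel-type), with no stereocenter formed.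

Step 2
Reactants: 2 1,1-dibromopentane; 3 dibromoacetaldehyde
Product: 6 (S)-1,1,3,3-tetrabromoheptan-2-ol, via (1,1-dibromopentyl)lithium 4 (not isolated), via lithium (S)-1,1,3,3-tetrabromoheptan-2-olate 5 (not isolated)
Conditions: the required enantiomer of 2-(pyrrolidin-1-ylmethyl)pyrrolidine, n-BuLi (Li amide, 2 equiv), Et2O–THF, −110 °C; then 3; AcOH, −110 °C
Reagents that add atoms: none
Why: Proposed new method: the chiral lithium amide deprotonates 2 at its CHBr2 carbon and the carbenoid 4 stays in a chelated mixed amide–carbenoid aggregate, to whose lithium aldehyde 3 binds before the carbenoid carbon adds to C=O through a four-centre Li–C/C=O transition state, forming the C2–C3 bond and alkoxide 5. The closest known reaction types are the racemic 1,2-addition of 1,1-dibromoalkyllithiums to aldehydes and the enantioselective 1,2-addition of alkyllithiums to aldehydes inside mixed aggregates of chiral lithium amides; applying the second to a lithium carbenoid is the new element. No ring is closed in this step. The single new stereocenter C2 is controlled by the pyrrolidide ligand, which must expose the Re face of 3 so that the (S)-alkoxide results. The step needs carbonyl addition to outrun enolisation or Br–Li exchange of 3 and α-elimination of 4, which the high electrophilicity of the α,α-dibromo aldehyde and the −110 °C regime should secure. Protonation with AcOH at −110 °C keeps 5 from closing to an oxirane in the presence of amine and lithium salts.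

Step 3
Reactants: 6 (S)-1,1,3,3-tetrabromoheptan-2-ol
Product: 8 (2R,3S)-2-bromo-3-(1,1-dibromopentyl)oxirane, via sodium (S)-1,1,3,3-tetrabromoheptan-2-olate 7 (not isolated)
Conditions: NaH, THF, 0 °C
Reagents that add atoms: none
Why: Alkoxide 7 should displace one C1 bromide by intramolecular SN2 (3-exo-tet Williamson-type closure of a vicinal bromohydrin) at the CHBr2 carbon in preference to the fully substituted C3, with C2 keeping its configuration and C1 set as R because the rotamer that leaves the remaining bromine trans to the bulky 1,1-dibromopentyl group is the one that closes.

Compound list
1 | pentanal | CCCCC=O | starting material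
2 | 1,1-dibromopentane | CCCCC(Br)Br | intermediate
3 | dibromoacetaldehyde (2,2-dibromoethanal) | O=CC(Br)Br | starting material
4 | (1,1-dibromopentyl)lithium | [Li]C(Br)(Br)CCCC | intermediate (not isolated)
5 | lithium (S)-1,1,3,3-tetrabromoheptan-2-olate | CCCCC(Br)(Br)[C@@H](O[Li])C(Br)Br | intermediate (not isolated)
6 | (S)-1,1,3,3-tetrabromoheptan-2-ol | CCCCC(Br)(Br)[C@@H](O)C(Br)Br | intermediate
7 | sodium (S)-1,1,3,3-tetrabromoheptan-2-olate | CCCCC(Br)(Br)[C@@H](O[Na])C(Br)Br | intermediate (not isolated)
8 | (2R,3S)-2-bromo-3-(1,1-dibromopentyl)oxirane (trans) | CCCCC(Br)(Br)[C@H]1O[C@@H]1Br | target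

Total step count: 3
Longest linear sequence: 3

Steps most likely to fail

Step 2 (Proposed new method). The mixed aggregate may give poor facial selectivity, and the amide or the carbenoid may enolise the aldehyde or attack its bromines instead of adding to the carbonyl group. The fallback uses known chemistry, sets out from 2 and 3 and comes back at 6. Deprotonation of 2 with LDA (THF–Et2O, −105 °C) gives 4, which adds to 3 without facial control to give racemic lithium 1,1,3,3-tetrabromoheptan-2-olate F1, protonated cold with AcOH to racemic 1,1,3,3-tetrabromoheptan-2-ol F2. Dess–Martin oxidation (CH2Cl2, NaHCO3, 0 °C) would give 1,1,3,3-tetrabromoheptan-2-one F3. Corey–Bakshi–Shibata reduction with (R)-Me-CBS and catecholborane (toluene, −78 °C), in which the 1,1-dibromopentyl group acts as the large substituent, should return the (S)-alcohol 6. The C2–C3 bond is still formed by the carbenoid addition; only the control of C2 moves to the reduction.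

Step 3. Ring closure may take place at the fully substituted C3 instead of C1, and lithium or sodium salts or acidic supports may trigger rearrangement of the α-bromo oxirane to an α-bromo carbonyl compound. The fallback sets out from 6 and comes back at 8. It is an enzymatic ring closure with a halohydrin dehalogenase (HheC-type, screened as a panel) in a Tris–sulfate buffer pH 8/MTBE two-phase system at 20 °C. The halide pocket of the enzyme should accept the terminal CHBr2 carbon only, and the catalytic tyrosine deprotonates the C2 hydroxyl. This fallback makes no new compound (F0).

Step 1. Enolisation of the aldehyde may lead to elimination to 1-bromopent-1-ene and to aldol self-condensation in place of gem-dibromination. The fallback sets out from 1 and comes back at 2. Condensation with hydrazine hydrate (EtOH, 0 °C) gives pentanal hydrazone F4. Oxidative gem-dibromination with CuBr2 and t-BuOLi (THF, rt) should then give 2 with loss of nitrogen.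

Further compounds
F1 | step 2 | racemic lithium 1,1,3,3-tetrabromoheptan-2-olate | CCCCC(Br)(Br)C(O[Li])C(Br)Br
F2 | step 2 | racemic 1,1,3,3-tetrabromoheptan-2-ol | CCCCC(Br)(Br)C(O)C(Br)Br
F3 | step 2 | 1,1,3,3-tetrabromoheptan-2-one | CCCCC(Br)(Br)C(=O)C(Br)Br
F0 | step 3 | none | none
F4 | step 1 | pentanal hydrazone | CCCCC=NN
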